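**Plan**

- Retrosynthesis: after masking 7-OH as a MOM ether, ring C is cut at C3–C4 together with the C2–H bond (a hydroacylation transform), giving aldehyde/aryl 1-arylvinyl ether 14. The C2=C3 double bond of 14 comes from HBr loss from bromo ether 13, which is cut at O1–C2 into salicylaldehyde 8 and bromohydrin 12.
- 8 is cut at C8–prenyl and at C4a–CHO (two directed lithiations of resorcinol bis-MOM ether). 12 is cut back to 4'-hydroxyacetophenone and isoprene (pyran ring of the chroman).
- Forward order: pyran ring of ring B, then the O1–C2 ether link, then C2=C3, and ring C last by C3–C4 bond formation; the 7-O-MOM group is removed at the end.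
- Enabling feature: C2 carries one H, C3 is an unsubstituted CH2, and the C4 carbonyl sits on ring A ortho to O1. Ring C is therefore the formal adduct of a C4 aldehyde C–H across a C2=C3 aryl vinyl ether held by O1.
- Stereochemistry: the only stereocentre, C2 (S), is set in the ring-closing step by hydride delivery from a chiral bisphosphine rhodium catalyst to the prochiral enol ether. The racemic centre of 12 and 13 is erased in step 9.

Key step: step 10

Assumption: the bisphosphine is used as the enantiomer that delivers the (2S) product; the sense of induction must be established.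

**Route**

Step 1
Reactants: 1 resorcinol
Product: 2 1,3-bis(methoxymethoxy)benzene
Conditions: MOMCl (2.4 equiv), i-Pr2NEt, CH2Cl2, 0 °C to rt
Reagents that add atoms: chloromethyl methyl ether, COCCl
Why: O-alkylation of both phenols with the chloromethyl ether (Williamson-type acetal formation) protects them and installs the directing groups for the two lithiations.

Step 2
Reactants: 2 1,3-bis(methoxymethoxy)benzene
Product: 4 1,3-bis(methoxymethoxy)-2-(3-methylbut-2-en-1-yl)benzene, via aryllithium 3 (not isolated)
Conditions: n-BuLi, THF, 0 °C to rt; CuI (10 mol %), prenyl bromide, -78 °C to rt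
Reagents that add atoms: prenyl bromide, CC(C)=CCBr
Why: directed ortho-metalation should occur at the C–H flanked by both OMOM groups, and copper-assisted SN2 alkylation of the aryllithium with prenyl bromide places the linear prenyl group at the future C8.

Step 3
Reactants: 4 1,3-bis(methoxymethoxy)-2-(3-methylbut-2-en-1-yl)benzene
Product: 7 2,4-bis(methoxymethoxy)-3-(3-methylbut-2-en-1-yl)benzaldehyde, via aryllithium 5 (not isolated), via lithium hemiaminolate 6 (not isolated)
Conditions: n-BuLi, TMEDA, THF, -20 to 0 °C; DMF; H2O
Reagents that add atoms: N,N-dimethylformamide, CN(C)C=O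
Why: a second directed ortho-metalation next to an OMOM group (the two remaining ortho positions are equivalent) followed by formylation with DMF should place the C4 carbon ortho to the future O1.

Step 4
Reactants: 7 2,4-bis(methoxymethoxy)-3-(3-methylbut-2-en-1-yl)benzaldehyde
Product: 8 2-hydroxy-4-(methoxymethoxy)-3-(3-methylbut-2-en-1-yl)benzaldehyde
Conditions: HCl (cat., 0.5 M in MeOH), 0 °C to rt, stopped at mono-cleavage
Reagents that add atoms: none
Why: acid-catalysed acetal methanolysis should be faster for the MOM group ortho to the formyl group, whose carbonyl assists cleavage and hydrogen-bonds the freed phenol, a known selectivity for ortho-carbonyl MOM ethers.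

Step 5
Reactants: 9 4'-hydroxyacetophenone
Product: 10 1-(2,2-dimethylchroman-6-yl)ethan-1-one
Conditions: isoprene, 85% H3PO4, xylene, 30–35 °C
Reagents that add atoms: isoprene, C=CC(C)=C
Why: acid-catalysed Friedel–Crafts ortho-prenylation of the para-blocked phenol followed by Markovnikov hydroalkoxylation of the prenyl alkene should close the 2,2-dimethylchroman ring with the acetyl group para to oxygen.

Step 6
Reactants: 10 1-(2,2-dimethylchroman-6-yl)ethan-1-one
Product: 11 2-bromo-1-(2,2-dimethylchroman-6-yl)ethan-1-one
Conditions: CuBr2 (2 equiv), EtOAc/CHCl3, reflux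
Reagents that add atoms: copper dibromide, Br[Cu]Br
Why: alpha-bromination of an aryl methyl ketone through its enol with CuBr2 should stop at the monobromide and spare the electron-rich ring.

Step 7
Reactants: 11 2-bromo-1-(2,2-dimethylchroman-6-yl)ethan-1-one
Product: 12 rac-2-bromo-1-(2,2-dimethylchroman-6-yl)ethan-1-ol
Conditions: NaBH4, MeOH, 0 °C; aq NH4Cl
Reagents that add atoms: none
Why: borohydride carbonyl reduction with a mildly acidic quench should give the bromohydrin without epoxide closure; the racemic carbinol is acceptable because this centre is erased in step 9.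

Step 8
Reactants: 8 2-hydroxy-4-(methoxymethoxy)-3-(3-methylbut-2-en-1-yl)benzaldehyde; 12 rac-2-bromo-1-(2,2-dimethylchroman-6-yl)ethan-1-ol
Product: 13 rac-2-[2-bromo-1-(2,2-dimethylchroman-6-yl)ethoxy]-4-(methoxymethoxy)-3-(3-methylbut-2-en-1-yl)benzaldehyde
Conditions: PPh3, DIAD, toluene, 0 °C to rt
Reagents that add atoms: none
Why: Mitsunobu etherification, in which the acidic salicylaldehyde phenol protonates the betaine and its phenoxide displaces the benzylic oxyphosphonium, should form the O1–C2 bond while aldehyde, MOM ether and prenyl group stay inert.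

Step 9
Reactants: 13 rac-2-[2-bromo-1-(2,2-dimethylchroman-6-yl)ethoxy]-4-(methoxymethoxy)-3-(3-methylbut-2-en-1-yl)benzaldehyde
Product: 14 2-{[1-(2,2-dimethylchroman-6-yl)ethenyl]oxy}-4-(methoxymethoxy)-3-(3-methylbut-2-en-1-yl)benzaldehyde
Conditions: t-BuOK, THF, 0 °C; chromatography on Et3N-deactivated silica
Reagents that add atoms: none
Why: E2 dehydrobromination of a 2-bromoethyl aryl ether, the classical entry to aryl vinyl ethers, can only use the benzylic C–H and so should give the 1,1-disubstituted enol ether, the aldehyde being non-enolisable.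

Step 10
Reactants: 14 2-{[1-(2,2-dimethylchroman-6-yl)ethenyl]oxy}-4-(methoxymethoxy)-3-(3-methylbut-2-en-1-yl)benzaldehyde
Product: 15 (2S)-2-(2,2-dimethylchroman-6-yl)-7-(methoxymethoxy)-8-(3-methylbut-2-en-1-yl)chroman-4-one
Conditions: [Rh(nbd)2]BF4 (5 mol %), DTBM-SEGPHOS (5.5 mol %, the enantiomer that gives 2S), H2 activation then Ar, 4 Å MS, ClCH2CH2Cl, 40 °C
Reagents that add atoms: none
Why: Proposed new method: the monovalent rhodium cation should add oxidatively into the aldehyde C–H bond of 14 to give an acyl hydride of trivalent rhodium, the enol ether C=C then inserts into Rh–H with hydride going to the internal carbon (future C2) so that a seven-membered acyl alkyl rhodacycle (Rh, C4, C4a, C8a, O1, C2, C3) results, and C–C reductive elimination forms the C3–C4 bond and returns monovalent rhodium. The closest known reaction type is the rhodium bisphosphine-catalysed enantioselective intramolecular alkene hydroacylation that turns 4-substituted pent-4-enals into 3-substituted cyclopentanones and 2-(1-substituted vinyl)benzaldehydes into 3-substituted indanones, together with ether-assisted hydroacylations that close larger benzo-fused ketone rings; an aryl 1-arylvinyl ether closing to a chroman-4-one has not been shown. Ring C closes in the 6-endo-trig mode, the acyl carbon bonding to the terminal CH2 of the 1,1-disubstituted alkene. The new stereocentre C2 arises by hydride delivery to one enantiotopic face of the enol ether inside the chiral pocket of the bisphosphine, so the ligand alone controls it, and the neutral conditions leave the base-labile flavanone centre untouched. The step needs 6-endo over 5-exo closure, hydroacylation over decarbonylation and inertness of the prenyl group: the 5-exo path would demand a tertiary alkyl rhodium and a quaternary C2 in a strained benzofuranone, the ortho ether oxygen O1 can hold the acyl rhodium hydride in a five-membered chelate that retards CO extrusion, and the trisubstituted prenyl alkene at C8 is meta to the acyl carbon and cannot reach the metal within a ring.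

Step 11
Reactants: 15 (2S)-2-(2,2-dimethylchroman-6-yl)-7-(methoxymethoxy)-8-(3-methylbut-2-en-1-yl)chroman-4-one
Product: 16 euchrenone a17, (2S)-2-(2,2-dimethylchroman-6-yl)-7-hydroxy-8-(3-methylbut-2-en-1-yl)chroman-4-one
Conditions: HCl (1 M in MeOH), rt to 40 °C
Reagents that add atoms: none
Why: acid-catalysed acetal methanolysis of the aryl MOM ether under mild conditions should spare the prenyl group, the chroman and C2, since flavanones epimerise by base-induced ring opening and not in dilute acid.

**Compound list**

1 | resorcinol | Oc1cccc(O)c1 | starting material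
2 | 1,3-bis(methoxymethoxy)benzene | COCOc1cccc(OCOC)c1 | intermediate
3 | [2,6-bis(methoxymethoxy)phenyl]lithium | [Li]c1c(OCOC)cccc1OCOC | intermediate
4 | 1,3-bis(methoxymethoxy)-2-(3-methylbut-2-en-1-yl)benzene | CC(C)=CCc1c(OCOC)cccc1OCOC | intermediate
5 | [2,4-bis(methoxymethoxy)-3-(3-methylbut-2-en-1-yl)phenyl]lithium | CC(C)=CCc1c(OCOC)ccc([Li])c1OCOC | intermediate
6 | lithium [2,4-bis(methoxymethoxy)-3-(3-methylbut-2-en-1-yl)phenyl](dimethylamino)methanolate | CC(C)=CCc1c(OCOC)ccc(C(O[Li])N(C)C)c1OCOC | intermediate
7 | 2,4-bis(methoxymethoxy)-3-(3-methylbut-2-en-1-yl)benzaldehyde | CC(C)=CCc1c(OCOC)ccc(C=O)c1OCOC | intermediate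
8 | 2-hydroxy-4-(methoxymethoxy)-3-(3-methylbut-2-en-1-yl)benzaldehyde | CC(C)=CCc1c(OCOC)ccc(C=O)c1O | intermediate
9 | 4'-hydroxyacetophenone | CC(=O)c1ccc(O)cc1 | starting material
10 | 1-(2,2-dimethylchroman-6-yl)ethan-1-one | CC(=O)c1ccc2OC(C)(C)CCc2c1 | intermediate
11 | 2-bromo-1-(2,2-dimethylchroman-6-yl)ethan-1-one | O=C(CBr)c1ccc2OC(C)(C)CCc2c1 | intermediate
12 | rac-2-bromo-1-(2,2-dimethylchroman-6-yl)ethan-1-ol | OC(CBr)c1ccc2OC(C)(C)CCc2c1 | intermediate
13 | rac-2-[2-bromo-1-(2,2-dimethylchroman-6-yl)ethoxy]-4-(methoxymethoxy)-3-(3-methylbut-2-en-1-yl)benzaldehyde | CC(C)=CCc1c(OCOC)ccc(C=O)c1OC(CBr)c1ccc2OC(C)(C)CCc2c1 | intermediate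
14 | 2-{[1-(2,2-dimethylchroman-6-yl)ethenyl]oxy}-4-(methoxymethoxy)-3-(3-methylbut-2-en-1-yl)benzaldehyde | CC(C)=CCc1c(OCOC)ccc(C=O)c1OC(=C)c1ccc2OC(C)(C)CCc2c1 | intermediate
15 | (2S)-2-(2,2-dimethylchroman-6-yl)-7-(methoxymethoxy)-8-(3-methylbut-2-en-1-yl)chroman-4-one | CC(C)=CCc1c(OCOC)ccc2c1O[C@H](c1ccc3c(c1)CCC(C)(C)O3)CC2=O | intermediate
16 | euchrenone a17, (2S)-2-(2,2-dimethylchroman-6-yl)-7-hydroxy-8-(3-methylbut-2-en-1-yl)chroman-4-one | CC(C)=CCc1c(O)ccc2c1O[C@H](c1ccc3c(c1)CCC(C)(C)O3)CC2=O | target

**Step count**

Total: 11 steps. Longest linear sequence: 8 steps (1, 2, 3, 4, 8, 9, 10, 11 from resorcinol); the side branch is steps 5–7.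

**Steps most likely to fail**

1. Step 10 (proposed new method). What may go wrong: CO extrusion from the acyl rhodium hydride outrunning the slower six-ring closure, acid-triggered hydrolysis or Prins-type closure of the enol ether onto the aldehyde, 5-exo insertion, or poor facial selectivity in the hydride transfer. Fallback by known chemistry: it sets out from bromo ketone 11, with phenol 8 as partner, and comes back to the route at 15. Ketone 11 is reduced with (S)-2-methyl-CBS-oxazaborolidine (10 mol %) and BH3·SMe2 in THF to (S)-2-bromo-1-(2,2-dimethylchroman-6-yl)ethan-1-ol F1. Mitsunobu coupling of F1 with 8 (PPh3, DIAD, toluene, 0 °C) should proceed with inversion to (R)-2-[2-bromo-1-(2,2-dimethylchroman-6-yl)ethoxy]-4-(methoxymethoxy)-3-(3-methylbut-2-en-1-yl)benzaldehyde F2. An N-heterocyclic carbene generated from 3-benzyl-5-(2-hydroxyethyl)-4-methylthiazolium chloride (20 mol %) and DBU (1.1 equiv) in 1,4-dioxane then converts the aldehyde into its Breslow intermediate, which displaces the primary bromide intramolecularly and closes the same C3–C4 bond to give 15. This is the known carbene-catalysed nucleophilic substitution route to chroman-4-ones; C2 is not touched, and the change from (R) in F2 to (S) in 15 is only a change of priorities. The base is limited to about one equivalent and the reaction stopped at full conversion, because flavanones can racemise by reversible ring opening under base.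

2. Step 8. What may go wrong: slow displacement by the hindered, intramolecularly hydrogen-bonded phenol flanked by formyl and prenyl groups, with epoxide closure or elimination of the activated bromohydrin taking over. Fallback: it sets out from ketone 10, with phenol 8 as partner, and comes back to the route at 14, bypassing steps 7 to 9. Ketone 10 is converted with (PhO)3P, Br2 and Et3N in CH2Cl2 (-60 °C to reflux) into 6-(1-bromoethenyl)-2,2-dimethylchroman F3. Ullmann-type C–O coupling of 8 with F3 (CuI 10 mol %, N,N-dimethylglycine hydrochloride, Cs2CO3, 1,4-dioxane, 60–90 °C) should then give vinyl ether 14 directly.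

3. Step 9. What may go wrong: alkoxide attack on the aldehyde, substitution in place of elimination, or hydrolysis of the acid-labile enol ether during isolation. Fallback: it sets out from 13 and comes back to the route at 14 by a neutral oxidative syn-elimination. Bromide 13 is treated with benzeneselenol and Et3N in THF to give 4-(methoxymethoxy)-3-(3-methylbut-2-en-1-yl)-2-[1-(2,2-dimethylchroman-6-yl)-2-(phenylselanyl)ethoxy]benzaldehyde F4. Oxidation with NaIO4 and NaHCO3 in aqueous MeOH gives the corresponding selenoxide F5, which is not isolated. Warming F5 in toluene with i-Pr2NH should bring about selenoxide syn-elimination through the only available beta-hydrogen, the benzylic C–H, to give 14.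

**Further compounds**

F1 | step 10 | (S)-2-bromo-1-(2,2-dimethylchroman-6-yl)ethan-1-ol | O[C@@H](c1ccc2OC(C)(C)CCc2c1)CBr
F2 | step 10 | (R)-2-[2-bromo-1-(2,2-dimethylchroman-6-yl)ethoxy]-4-(methoxymethoxy)-3-(3-methylbut-2-en-1-yl)benzaldehyde | CC(C)=CCc1c(OCOC)ccc(C=O)c1O[C@H](c1ccc2OC(C)(C)CCc2c1)CBr
F3 | step 8 | 6-(1-bromoethenyl)-2,2-dimethylchroman | C=C(Br)c1ccc2OC(C)(C)CCc2c1
F4 | step 9 | 4-(methoxymethoxy)-3-(3-methylbut-2-en-1-yl)-2-[1-(2,2-dimethylchroman-6-yl)-2-(phenylselanyl)ethoxy]benzaldehyde | CC(C)=CCc1c(OCOC)ccc(C=O)c1OC(C[Se]c1ccccc1)c1ccc2OC(C)(C)CCc2c1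
F5 | step 9 | 4-(methoxymethoxy)-3-(3-methylbut-2-en-1-yl)-2-[1-(2,2-dimethylchroman-6-yl)-2-(phenylseleninyl)ethoxy]benzaldehyde | CC(C)=CCc1c(OCOC)ccc(C=O)c1OC(C[Se](=O)c1ccccc1)c1ccc2OC(C)(C)CCc2c1
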